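**Retrosynthetic overview**
- The target is opened at the C4 acetate, the C4 carbinol and the axial C6 methyl, giving a tricyclo[5.3.1.0(3,8)]undecadienone; these three features are added late under substrate control.
- The tricyclic core comes from an intramolecular double Michael ([4+2]) reaction of a (4S)-4,4-disubstituted cyclohex-2-enone carrying a tigloyl-ethyl tether; ring B and the bicyclo[2.2.2]octane close in the same step.
- The quaternary carbon comes from a new enantioselective Diels–Alder/retro-aldol relay between a 4-alkyl-1-silyloxycyclohexa-1,3-diene and (E)-4-methylhexa-1,4-dien-3-one.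
- The diene comes from Birch reduction of a 4-alkylanisole; its (S)-tertiary allylic alcohol is made by carboalumination, Sharpless epoxidation and zinc-induced opening of the epoxy iodide.
- Ring order: anisole ring, then cyclohexenone (ring A), then ring B together with the bridging bonds.

Assumption: alkyne 1 is bought as a catalogue compound; the sense of induction in step 9 is assigned by analogy (the enantiomeric catalyst is equally available); TES = triethylsilyl, TBS = tert-butyldimethylsilyl; tricyclic compounds keep the tricyclo[5.3.1.0(3,8)]undecane locants of the target throughout.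

**Route**

Step 1
Reactants: 1 1-(but-3-yn-1-yl)-4-methoxybenzene
Product: 4 (2E)-5-(4-methoxyphenyl)-3-methylpent-2-en-1-ol, via alkenyldimethylalane 2 (not isolated), via lithium alkenylalanate 3 (not isolated)
Conditions: Me3Al (2.5 equiv), Cp2ZrCl2 (0.25 equiv), CH2Cl2, 0 to 23 °C; nBuLi, THF, −78 °C; (CH2O)n, 23 °C; aq HCl
Reagents that add atoms: trimethylaluminium C[Al](C)C; paraformaldehyde (as formaldehyde) C=O
Why: Zirconium-catalysed syn-carboalumination of the terminal alkyne (Negishi carboalumination) puts the methyl group on the internal carbon and aluminium on the terminus, and the derived alanate adds to formaldehyde with retention, so only the E trisubstituted allylic alcohol forms.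

Step 2
Reactants: 4 (2E)-5-(4-methoxyphenyl)-3-methylpent-2-en-1-ol
Product: 5 {(2S,3S)-3-[2-(4-methoxyphenyl)ethyl]-3-methyloxiran-2-yl}methanol
Conditions: Ti(OiPr)4 (10 mol %), L-(+)-diethyl tartrate (12 mol %), tBuOOH, 4 Å sieves, CH2Cl2, −20 °C
Reagents that add atoms: tert-butyl hydroperoxide CC(C)(C)OO
Why: Sharpless asymmetric epoxidation of a geraniol-type E allylic alcohol; the L-(+)-tartrate ligand delivers oxygen to the face that gives the (2S,3S)-epoxide, which fixes the future side-chain carbinol centre.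

Step 3
Reactants: 5 {(2S,3S)-3-[2-(4-methoxyphenyl)ethyl]-3-methyloxiran-2-yl}methanol
Product: 6 (2R,3S)-2-(iodomethyl)-3-[2-(4-methoxyphenyl)ethyl]-3-methyloxirane
Conditions: I2, PPh3, imidazole, THF, 0 °C
Reagents that add atoms: iodine II
Why: Appel-type iodination of the primary alcohol under neutral conditions leaves the epoxide untouched; no stereocentre is altered (the C2 descriptor changes only because iodine changes the priorities).

Step 4
Reactants: 6 (2R,3S)-2-(iodomethyl)-3-[2-(4-methoxyphenyl)ethyl]-3-methyloxirane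
Product: 7 (3S)-5-(4-methoxyphenyl)-3-methylpent-1-en-3-ol
Conditions: Zn dust, AcOH, EtOH, 23 °C
Reagents that add atoms: none
Why: Zinc inserts into the C–I bond and β-elimination opens the epoxide (reductive elimination of a 2,3-epoxy iodide) to the tertiary allylic alcohol; the C3–O bond is never broken, so the (S) centre is retained.

Step 5
Reactants: 7 (3S)-5-(4-methoxyphenyl)-3-methylpent-1-en-3-ol
Product: 9 4-[(3S)-3-hydroxy-3-methylpent-4-en-1-yl]cyclohex-3-en-1-one, via dihydroanisole enol ether 8 (not isolated)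
Conditions: Li, NH3 (l), tBuOH, THF, −78 °C; NH4Cl; then (CO2H)2, THF–H2O, 23 °C
Reagents that add atoms: water O
Why: Birch reduction of the 4-alkylanisole gives the 1-methoxy-1,4-diene while the isolated vinyl group and the lithium alkoxide are inert to Li/NH3, and mild oxalic-acid hydrolysis of the enol ether gives the β,γ-enone without ionising the tertiary allylic alcohol.

Step 6
Reactants: 9 4-[(3S)-3-hydroxy-3-methylpent-4-en-1-yl]cyclohex-3-en-1-one
Product: 10 triethyl[(4-{(3S)-3-methyl-3-[(triethylsilyl)oxy]pent-4-en-1-yl}cyclohexa-1,3-dien-1-yl)oxy]silane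
Conditions: Et3SiOTf (2.4 equiv), Et3N, CH2Cl2, −78 to 0 °C
Reagents that add atoms: triethylsilyl trifluoromethanesulfonate CC[Si](CC)(CC)OS(=O)(=O)C(F)(F)F
Why: Soft enolisation (silyl triflate/amine) removes the doubly activated proton between the carbonyl and the ring alkene, giving the conjugated 1-silyloxy-1,3-diene, and silylates the tertiary alcohol in the same operation.

Step 7
Reactants: 11 (2E)-2-methylbut-2-enal
Product: 12 (4E)-4-methylhexa-1,4-dien-3-ol (racemic)
Conditions: CH2=CHMgBr, THF, −78 to 0 °C; aq NH4Cl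
Reagents that add atoms: vinylmagnesium bromide C=C[Mg]Br
Why: Grignard 1,2-addition to the enal; the new carbinol centre is racemic and is removed in step 8.

Step 8
Reactants: 12 (4E)-4-methylhexa-1,4-dien-3-ol
Product: 13 (4E)-4-methylhexa-1,4-dien-3-one
Conditions: MnO2, CH2Cl2, 23 °C
Reagents that add atoms: none
Why: MnO2 oxidation of the doubly allylic alcohol gives the cross-conjugated divinyl ketone without touching the E alkene; it is used freshly prepared.

Step 9
Reactants: 10 triethyl[(4-{(3S)-3-methyl-3-[(triethylsilyl)oxy]pent-4-en-1-yl}cyclohexa-1,3-dien-1-yl)oxy]silane; 13 (4E)-4-methylhexa-1,4-dien-3-one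
Product: 15 (4S)-4-[(3S)-3-hydroxy-3-methylpent-4-en-1-yl]-4-[(4E)-4-methyl-3-oxohex-4-en-1-yl]cyclohex-2-en-1-one, via bicyclooctene cycloadduct 14 (not isolated)
Conditions: (R)-3,3-diphenyl-1-(2-methylphenyl)tetrahydro-1H,3H-pyrrolo[1,2-c][1,3,2]oxazaborole·HN(SO2CF3)2 (20 mol %), CH2Cl2, −78 °C; then Bu4NF, THF, −40 to 0 °C; AcOH
Reagents that add atoms: none
Why: Proposed new method: an enantioselective Diels–Alder/retro-aldol relay that amounts to a catalytic asymmetric γ-alkylation of a cyclohexenone at a fully substituted carbon; the cationic oxazaborolidine binds the carbonyl of 13 on the side of its unsubstituted vinyl group (the tiglyl side is too hindered) and shields one face of that enone, the diene adds endo with its alkyl-bearing terminus (largest HOMO coefficient, para to the silyloxy group) to the CH2 terminus, so the diene face used and hence the (S) quaternary carbon follow from catalyst face selectivity combined with the endo rule, and fluoride then frees the bridgehead alkoxide whose strain-driven retro-aldol cleaves the bond to the ketone α-carbon, erasing the two auxiliary stereocentres and leaving the 4,4-disubstituted enone; the closest known reaction types are oxazaborolidinium-catalysed enantioselective Diels–Alder reactions of acyclic enones with silyloxydienes and the racemic Diels–Alder/retro-aldol sequence of 1-silyloxycyclohexa-1,3-dienes with vinyl ketones, neither shown for a 4-alkyl diene terminus that becomes a quaternary stereocentre or for a divinyl ketone.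

Step 10
Reactants: 15 (4S)-4-[(3S)-3-hydroxy-3-methylpent-4-en-1-yl]-4-[(4E)-4-methyl-3-oxohex-4-en-1-yl]cyclohex-2-en-1-one
Product: 18 (1R,2R,3S,7R,8S)-10-(TBS-oxy)-7-[(3S)-3-(TBS-oxy)-3-methylpent-4-en-1-yl]-2,3-dimethyltricyclo[5.3.1.0(3,8)]undec-9-en-4-one, via dilithium ring dienolate 16 (not isolated), via tricyclic lithium enolate 17 (not isolated)
Conditions: LiN(SiMe3)2 (2.2 equiv), THF, −78 to 0 °C; then tBuMe2SiOTf (2.5 equiv), −78 °C
Reagents that add atoms: tert-butyldimethylsilyl trifluoromethanesulfonate CC(C)(C)[Si](C)(C)OS(=O)(=O)C(F)(F)F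
Why: Intramolecular double Michael reaction (anionic [4+2]) in which only the ring cross-conjugated dienolate has a productive path (the side-chain enolate can only revert by proton transfer or reversible aldol), the three-atom tether on the quaternary carbon forces addition to one diene face (sets both bridgeheads C1 and C8), the E tigloyl geometry places the two methyl-bearing carbons cis (sets C2 and C3), and the bicyclooctanone enolate formed by the second Michael step is trapped as its silyl enol ether, which keeps the two carbonyl groups differentiated.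

Step 11
Reactants: 18 (1R,2R,3S,7R,8S)-10-(TBS-oxy)-7-[(3S)-3-(TBS-oxy)-3-methylpent-4-en-1-yl]-2,3-dimethyltricyclo[5.3.1.0(3,8)]undec-9-en-4-one
Product: 19 (1R,2R,3S,7S,8S)-10-(TBS-oxy)-7-[(3S)-3-(TBS-oxy)-3-methylpent-4-en-1-yl]-2,3-dimethyltricyclo[5.3.1.0(3,8)]undeca-5,9-dien-4-one
Conditions: LiN(iPr)2, THF, −78 °C; PhS(Cl)=NtBu, −78 °C
Reagents that add atoms: none
Why: Mukaiyama dehydrogenation: the only enolisable position is the CH2 next to the ring-B ketone, the enolate is sulfenylated by the sulfinimidoyl chloride and syn-elimination gives the enone at low temperature; no stereocentre is touched (the C7 descriptor changes only through the new double bond).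

Step 12
Reactants: 19 (1R,2R,3S,7S,8S)-10-(TBS-oxy)-7-[(3S)-3-(TBS-oxy)-3-methylpent-4-en-1-yl]-2,3-dimethyltricyclo[5.3.1.0(3,8)]undeca-5,9-dien-4-one
Product: 20 (1R,2R,3S,6R,7S,8S)-10-(TBS-oxy)-7-[(3S)-3-(TBS-oxy)-3-methylpent-4-en-1-yl]-2,3,6-trimethyltricyclo[5.3.1.0(3,8)]undec-9-en-4-one
Conditions: Me2CuLi (from MeLi and CuI), Et2O, −40 to 0 °C; aq NH4Cl
Reagents that add atoms: lithium dimethylcuprate [Li+].C[Cu-]C
Why: Cuprate 1,4-addition; the stereoelectronically preferred axial attack on the ring-B enone is also the attack anti to the axial CH2 bridge on the neighbouring quaternary carbon (the situation of 1α-methylation of Δ1-3-keto steroids), giving the axial (6R) methyl group.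

Step 13
Reactants: 20 (1R,2R,3S,6R,7S,8S)-10-(TBS-oxy)-7-[(3S)-3-(TBS-oxy)-3-methylpent-4-en-1-yl]-2,3,6-trimethyltricyclo[5.3.1.0(3,8)]undec-9-en-4-one
Product: 21 (1R,2R,3S,4R,6R,7S,8S)-10-(TBS-oxy)-7-[(3S)-3-(TBS-oxy)-3-methylpent-4-en-1-yl]-2,3,6-trimethyltricyclo[5.3.1.0(3,8)]undec-9-en-4-ol
Conditions: SmI2, H2O, Et3N, THF, 23 °C
Reagents that add atoms: none
Why: Electron-transfer (ketyl) reduction gives the thermodynamically preferred alcohol: the bulky O–Sm group settles equatorial, away from the syn-axial C6 methyl, and protonation occurs axially, giving the equatorial (4R) alcohol; the silyl enol ether and the isolated vinyl group are inert.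

Step 14
Reactants: 21 (1R,2R,3S,4R,6R,7S,8S)-10-(TBS-oxy)-7-[(3S)-3-(TBS-oxy)-3-methylpent-4-en-1-yl]-2,3,6-trimethyltricyclo[5.3.1.0(3,8)]undec-9-en-4-ol
Product: 22 (1R,2R,3S,4R,6R,7S,8S)-10-(TBS-oxy)-7-[(3S)-3-(TBS-oxy)-3-methylpent-4-en-1-yl]-2,3,6-trimethyltricyclo[5.3.1.0(3,8)]undec-9-en-4-yl acetate
Conditions: Ac2O, Et3N, 4-(dimethylamino)pyridine (0.2 equiv), CH2Cl2, 23 °C
Reagents that add atoms: acetic anhydride CC(=O)OC(C)=O
Why: Nucleophile-catalysed acylation of the hindered equatorial secondary alcohol; the tertiary alcohol is silylated and the silyl enol ether is stable to the basic medium.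

Step 15
Reactants: 22 (1R,2R,3S,4R,6R,7S,8S)-10-(TBS-oxy)-7-[(3S)-3-(TBS-oxy)-3-methylpent-4-en-1-yl]-2,3,6-trimethyltricyclo[5.3.1.0(3,8)]undec-9-en-4-yl acetate
Product: 23 (1R,2R,3S,4R,6R,7S,8S)-7-[(3S)-3-hydroxy-3-methylpent-4-en-1-yl]-2,3,6-trimethyl-10-oxotricyclo[5.3.1.0(3,8)]undecan-4-yl acetate (target)
Conditions: HF·pyridine, pyridine, THF, 0 to 23 °C
Reagents that add atoms: none
Why: Fluoride-mediated desilylation cleaves the silyl enol ether (ketonisation gives the bicyclo[2.2.2]octanone, whose bridgehead α-carbon cannot epimerise) and the tertiary silyl ether, while the buffered medium leaves the acetate and the tertiary allylic alcohol intact.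

**Compound list**

1 | 1-(but-3-yn-1-yl)-4-methoxybenzene | C#CCCc1ccc(OC)cc1 | starting material
2 | [(1E)-4-(4-methoxyphenyl)-2-methylbut-1-en-1-yl]dimethylalane | C[Al](C)/C=C(\C)CCc1ccc(OC)cc1 | intermediate
3 | lithium butyl[(1E)-4-(4-methoxyphenyl)-2-methylbut-1-en-1-yl]dimethylalanate | [Li+].CCCC[Al-](C)(C)/C=C(\C)CCc1ccc(OC)cc1 | intermediate
4 | (2E)-5-(4-methoxyphenyl)-3-methylpent-2-en-1-ol | OC/C=C(\C)CCc1ccc(OC)cc1 | intermediate
5 | {(2S,3S)-3-[2-(4-methoxyphenyl)ethyl]-3-methyloxiran-2-yl}methanol | OC[C@@H]1O[C@@]1(C)CCc2ccc(OC)cc2 | intermediate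
6 | (2R,3S)-2-(iodomethyl)-3-[2-(4-methoxyphenyl)ethyl]-3-methyloxirane | IC[C@@H]1O[C@@]1(C)CCc2ccc(OC)cc2 | intermediate
7 | (3S)-5-(4-methoxyphenyl)-3-methylpent-1-en-3-ol | C=C[C@@](C)(O)CCc1ccc(OC)cc1 | intermediate
8 | (3S)-5-(4-methoxycyclohexa-1,4-dien-1-yl)-3-methylpent-1-en-3-ol | C=C[C@@](C)(O)CCC1=CCC(OC)=CC1 | intermediate
9 | 4-[(3S)-3-hydroxy-3-methylpent-4-en-1-yl]cyclohex-3-en-1-one | C=C[C@@](C)(O)CCC1=CCC(=O)CC1 | intermediate
10 | triethyl[(4-{(3S)-3-methyl-3-[(triethylsilyl)oxy]pent-4-en-1-yl}cyclohexa-1,3-dien-1-yl)oxy]silane | C=C[C@@](C)(O[Si](CC)(CC)CC)CCC1=CC=C(O[Si](CC)(CC)CC)CC1 | intermediate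
11 | (2E)-2-methylbut-2-enal (tiglaldehyde) | C/C=C(\C)C=O | starting material
12 | (4E)-4-methylhexa-1,4-dien-3-ol, racemic | C/C=C(\C)C(O)C=C | intermediate
13 | (4E)-4-methylhexa-1,4-dien-3-one | C/C=C(\C)C(=O)C=C | intermediate
14 | (2E)-2-methyl-1-[(1R,2S,4S)-4-{(3S)-3-methyl-3-[(triethylsilyl)oxy]pent-4-en-1-yl}-1-[(triethylsilyl)oxy]bicyclo[2.2.2]oct-5-en-2-yl]but-2-en-1-one (endo adduct) | C=C[C@@](C)(O[Si](CC)(CC)CC)CC[C@]12C=C[C@](O[Si](CC)(CC)CC)(CC1)[C@H](C2)C(=O)/C(C)=C/C | intermediate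
15 | (4S)-4-[(3S)-3-hydroxy-3-methylpent-4-en-1-yl]-4-[(4E)-4-methyl-3-oxohex-4-en-1-yl]cyclohex-2-en-1-one | C=C[C@@](C)(O)CC[C@]1(CCC(=O)/C(C)=C/C)C=CC(=O)CC1 | intermediate
16 | dilithium salt of 15: side-chain alkoxide and ring cross-conjugated dienolate (ring O–Li on the 1,5-dien-1-olate) | C=C[C@@](C)(O[Li])CC[C@]1(CCC(=O)/C(C)=C/C)C=CC(O[Li])=CC1 | intermediate
17 | dilithium salt of the tricyclic 4-oxo-undec-9-en-10-olate with side-chain alkoxide (ring stereocentres as in 18) | C=C[C@@](C)(O[Li])CC[C@@]12C[C@H]3C(O[Li])=C[C@@H]1[C@](C)([C@@H]3C)C(=O)CC2 | intermediate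
18 | (1R,2R,3S,7R,8S)-10-(TBS-oxy)-7-[(3S)-3-(TBS-oxy)-3-methylpent-4-en-1-yl]-2,3-dimethyltricyclo[5.3.1.0(3,8)]undec-9-en-4-one | C=C[C@@](C)(O[Si](C)(C)C(C)(C)C)CC[C@@]12C[C@H]3C(O[Si](C)(C)C(C)(C)C)=C[C@@H]1[C@](C)([C@@H]3C)C(=O)CC2 | intermediate
19 | (1R,2R,3S,7S,8S)-10-(TBS-oxy)-7-[(3S)-3-(TBS-oxy)-3-methylpent-4-en-1-yl]-2,3-dimethyltricyclo[5.3.1.0(3,8)]undeca-5,9-dien-4-one | C=C[C@@](C)(O[Si](C)(C)C(C)(C)C)CC[C@@]12C[C@H]3C(O[Si](C)(C)C(C)(C)C)=C[C@@H]1[C@](C)([C@@H]3C)C(=O)C=C2 | intermediate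
20 | (1R,2R,3S,6R,7S,8S)-10-(TBS-oxy)-7-[(3S)-3-(TBS-oxy)-3-methylpent-4-en-1-yl]-2,3,6-trimethyltricyclo[5.3.1.0(3,8)]undec-9-en-4-one | C=C[C@@](C)(O[Si](C)(C)C(C)(C)C)CC[C@@]12C[C@H]3C(O[Si](C)(C)C(C)(C)C)=C[C@@H]1[C@](C)([C@@H]3C)C(=O)C[C@H]2C | intermediate
21 | (1R,2R,3S,4R,6R,7S,8S)-10-(TBS-oxy)-7-[(3S)-3-(TBS-oxy)-3-methylpent-4-en-1-yl]-2,3,6-trimethyltricyclo[5.3.1.0(3,8)]undec-9-en-4-ol | C=C[C@@](C)(O[Si](C)(C)C(C)(C)C)CC[C@@]12C[C@H]3C(O[Si](C)(C)C(C)(C)C)=C[C@@H]1[C@](C)([C@@H]3C)[C@H](O)C[C@H]2C | intermediate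
22 | (1R,2R,3S,4R,6R,7S,8S)-10-(TBS-oxy)-7-[(3S)-3-(TBS-oxy)-3-methylpent-4-en-1-yl]-2,3,6-trimethyltricyclo[5.3.1.0(3,8)]undec-9-en-4-yl acetate | C=C[C@@](C)(O[Si](C)(C)C(C)(C)C)CC[C@@]12C[C@H]3C(O[Si](C)(C)C(C)(C)C)=C[C@@H]1[C@](C)([C@@H]3C)[C@H](OC(C)=O)C[C@H]2C | intermediate
23 | (1R,2R,3S,4R,6R,7S,8S)-7-[(3S)-3-hydroxy-3-methylpent-4-en-1-yl]-2,3,6-trimethyl-10-oxotricyclo[5.3.1.0(3,8)]undecan-4-yl acetate | C=C[C@@](C)(O)CC[C@@]12C[C@H]3C(=O)C[C@@H]1[C@](C)([C@@H]3C)[C@H](OC(C)=O)C[C@H]2C | target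

**Step count and risks**

Total step count: 15. Longest linear sequence: 13 steps (steps 1–6 and 9–15); steps 7–8 make the dienophile.

The three steps most likely to fail:

Step 9 (the proposed new relay). The risks are low enantioselectivity at the quaternary carbon, acid-induced loss of the silyl dienol ether and Nazarov or polymerisation side reactions of 13. The fallback uses known chemistry, sets out from 10 and comes back at 14. Diene 10 and commercial 3-acryloyl-1,3-oxazolidin-2-one are combined under Cu(SbF6)2·(S,S)-2,2'-(propane-2,2-diyl)bis(4-tert-butyl-4,5-dihydro-1,3-oxazole) (10 mol %, CH2Cl2, −78 to −20 °C). This is the established chelate-controlled enantioselective Diels–Alder reaction of that imide, and it gives the endo imide cycloadduct F1. Me(MeO)NH·HCl with AlMe3 converts it into the Weinreb amide F2. The alkenyllithium made from (E)-2-bromobut-2-ene and tBuLi (retention, methyl groups cis) then gives ketone 14, which is desilylated and fragmented as in the second half of step 9.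

Step 10 (double Michael with enolate trapping). The risks are competing enolisation of the tether ketone and scrambling of the product enolate before silylation. The fallback sets out from 15 and comes back at 20. Enone 15 is warmed with pyrrolidine and AcOH (20 mol % each, toluene, 60 °C, then water); the cross-conjugated dienamine forms only at the unhindered ring enone and undergoes the same cycloaddition, giving the tricyclic diketone F3. 2-Iodoxybenzoic acid (DMSO, 70 °C) can dehydrogenate only the ring-B ketone, because the bicyclo[2.2.2]octanone cannot hold a double bond at a bridgehead; this gives the enedione F4. Me2CuLi adds as in step 12 to give the methyl diketone F5. tBuMe2SiOTf/Et3N at −78 °C then silylates the tertiary alcohol and enolises only the unhindered bicyclooctanone carbonyl (the ring-B ketone is by then flanked by a quaternary carbon and an axial methyl), which gives 20.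

Step 13 (configuration at C4). The risk is that the reduction gives the axial alcohol or a mixture. The fallback sets out from 20 and comes back at 21. LiAlH4 (THF, −78 °C) attacks from the equatorial direction, away from the axial methyl, and gives mainly the axial C4 epimer F6. Meerwein–Ponndorf–Verley/Oppenauer equilibration (Al(OiPr)3, acetone 0.2 equiv, iPrOH–toluene, 80 °C) then converts it into the equatorial alcohol 21, which is strongly favoured because the axial hydroxyl is syn-diaxial to the C6 methyl.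

Further compounds
F1 | step 9 | 3-({4-[(3S)-3-methyl-3-(TES-oxy)pent-4-en-1-yl]-1-(TES-oxy)bicyclo[2.2.2]oct-5-en-2-yl}carbonyl)-1,3-oxazolidin-2-one, endo, ring stereocentres as in 14 | C=C[C@@](C)(O[Si](CC)(CC)CC)CC[C@]12C=C[C@](O[Si](CC)(CC)CC)(CC1)[C@H](C2)C(=O)N3CCOC3=O
F2 | step 9 | N-methoxy-N-methyl-4-[(3S)-3-methyl-3-(TES-oxy)pent-4-en-1-yl]-1-(TES-oxy)bicyclo[2.2.2]oct-5-ene-2-carboxamide, ring stereocentres as in 14 | C=C[C@@](C)(O[Si](CC)(CC)CC)CC[C@]12C=C[C@](O[Si](CC)(CC)CC)(CC1)[C@H](C2)C(=O)N(C)OC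
F3 | step 10 | (1R,2R,3S,7R,8S)-7-[(3S)-3-hydroxy-3-methylpent-4-en-1-yl]-2,3-dimethyltricyclo[5.3.1.0(3,8)]undecane-4,10-dione | C=C[C@@](C)(O)CC[C@@]12C[C@H]3C(=O)C[C@@H]1[C@](C)([C@@H]3C)C(=O)CC2
F4 | step 10 | (1R,2R,3S,7S,8S)-7-[(3S)-3-hydroxy-3-methylpent-4-en-1-yl]-2,3-dimethyltricyclo[5.3.1.0(3,8)]undec-5-ene-4,10-dione | C=C[C@@](C)(O)CC[C@@]12C[C@H]3C(=O)C[C@@H]1[C@](C)([C@@H]3C)C(=O)C=C2
F5 | step 10 | (1R,2R,3S,6R,7S,8S)-7-[(3S)-3-hydroxy-3-methylpent-4-en-1-yl]-2,3,6-trimethyltricyclo[5.3.1.0(3,8)]undecane-4,10-dione | C=C[C@@](C)(O)CC[C@@]12C[C@H]3C(=O)C[C@@H]1[C@](C)([C@@H]3C)C(=O)C[C@H]2C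
F6 | step 13 | (1R,2R,3S,4S,6R,7S,8S)-10-(TBS-oxy)-7-[(3S)-3-(TBS-oxy)-3-methylpent-4-en-1-yl]-2,3,6-trimethyltricyclo[5.3.1.0(3,8)]undec-9-en-4-ol (C4 epimer of 21) | C=C[C@@](C)(O[Si](C)(C)C(C)(C)C)CC[C@@]12C[C@H]3C(O[Si](C)(C)C(C)(C)C)=C[C@@H]1[C@](C)([C@@H]3C)[C@@H](O)C[C@H]2C
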